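The plan rests on cutting C3–C4 of the 20-membered lactone ring. The feature exploited is the 1,4-dioxygenation C1(=O)/C4(OH) spanning the Z C2=C3 alkene. Its polarity is mismatched, because C3 and C4 are both natural electrophiles. C3 therefore enters as the iodide of an O19 iodopropiolate and C4 as a trans-epoxy aldehyde. A chromium-mediated reductive alkynylation joins them, closes the ring and creates the C4 carbinol in one operation. The linear ynoate also keeps O4 out of reach of C1, so butenolide formation is blocked until a final neutral semihydrogenation. The precursor is the open C4–C24 chain with the C5–C6 epoxide, O19 acylated, O21 and O23 as labile TES ethers.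

Key step: step 16

Numbering: target numbering is used throughout (C1 lactone carbonyl, round the ring to C19, side chain out to methyl C24). CIP letters belong to the compound named. C5, C19 and C21 change letter along the route through priority changes only, never through a change of geometry.

Ligand choice: the route is written for whichever antipode of the valinol-derived oxazoline–sulfonamide ligand sends C3 to the Re face of C4. Which one does so with an alkynylchromium has to be settled on a model trans-epoxy aldehyde, and both antipodes are equally accessible.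

Step 1
Reactants: 1 methyl (R)-3-hydroxybutanoate
Product: 2 methyl (R)-3-(triethylsilyloxy)butanoate
Conditions: TESCl, imidazole, CH2Cl2, 0 °C to rt
Reagents that add atoms: chlorotriethylsilane (TESCl), CC[Si](Cl)(CC)CC
Why: Imidazole-promoted silylation of a secondary alcohol is routine, C23 is taken unchanged from the chiral pool, and TES is preferred to bulkier silyl groups because it must later leave under very mild buffered fluoride in the presence of the epoxide and the ynoate.

Step 2
Reactants: 2 methyl (R)-3-(triethylsilyloxy)butanoate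
Product: 3 (R)-3-(triethylsilyloxy)butanal
Conditions: i-Bu2AlH (1.05 equiv), CH2Cl2, −78 °C
Reagents that add atoms: none
Why: Partial ester reduction with i-Bu2AlH at −78 °C stops at the tetrahedral aluminium hemiacetal, which releases the aldehyde only on work-up, and C23 is not adjacent to the carbonyl group and cannot epimerise.

Step 3
Reactants: 3 (R)-3-(triethylsilyloxy)butanal
Product: 5 (4S,6R)-6-(triethylsilyloxy)hept-1-en-4-ol, via homoallyl diisopinocampheylborinate 4 (not isolated)
Conditions: (−)-Ipc2BOMe [from (+)-α-pinene], allylMgBr, Et2O, −78 °C; 3, −78 °C; then NaOH, H2O2, 0 °C to rt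
Reagents that add atoms: allylmagnesium bromide, C=CC[Mg]Br
Why: Brown asymmetric allylboration proceeds through a chair-like six-membered transition state in which the isopinocampheyl groups derived from (+)-α-pinene expose the Si face of the aldehyde, so C21 is set 1,3-syn to C23 under reagent control, and oxidative work-up cleaves borinate 4.

Step 4
Reactants: 5 (4S,6R)-6-(triethylsilyloxy)hept-1-en-4-ol
Product: 6 tert-butyl (4S,6R)-6-(triethylsilyloxy)hept-1-en-4-yl carbonate
Conditions: Boc2O, DMAP, MeCN, rt
Reagents that add atoms: di-tert-butyl dicarbonate (Boc2O), CC(C)(C)OC(=O)OC(=O)OC(C)(C)C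
Why: DMAP-catalysed acylation with Boc2O converts the only hydroxyl into the tert-butyl carbonate that serves as the internal oxygen nucleophile of the next step, without touching C21.

Step 5
Reactants: 6 tert-butyl (4S,6R)-6-(triethylsilyloxy)hept-1-en-4-yl carbonate
Product: 7 (4R,6S)-4-(iodomethyl)-6-[(2R)-2-(triethylsilyloxy)propyl]-1,3-dioxan-2-one (cis)
Conditions: IBr, toluene, −85 °C
Reagents that add atoms: iodine monobromide, BrI
Why: Iodocarbonate cyclisation (electrophilic halocyclisation): the carbonate carbonyl oxygen opens the iodonium ion in a 6-exo manner through a chair with both substituents equatorial, which places O19 1,3-syn to O21, and loss of the tert-butyl group as its bromide makes the closure irreversible at low temperature.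

Step 6
Reactants: 7 (4R,6S)-4-(iodomethyl)-6-[(2R)-2-(triethylsilyloxy)propyl]-1,3-dioxan-2-one
Product: 9 (2S,4R)-1-[(2R)-oxiran-2-yl]-4-(triethylsilyloxy)pentan-2-ol, via iodo diol 8 (not isolated)
Conditions: K2CO3, MeOH, rt
Reagents that add atoms: none
Why: Base-mediated methanolysis of the cyclic carbonate gives iodo diol 8, whose C19 alkoxide displaces the neighbouring primary iodide (intramolecular Williamson reaction, 3-exo-tet), so the C19–O bond and its configuration are retained.

Step 7
Reactants: 9 (2S,4R)-1-[(2R)-oxiran-2-yl]-4-(triethylsilyloxy)pentan-2-ol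
Product: 10 (2R)-2-[(2S,4R)-2,4-bis(triethylsilyloxy)pentyl]oxirane
Conditions: TESCl, imidazole, DMAP (cat.), CH2Cl2, 0 °C
Reagents that add atoms: chlorotriethylsilane (TESCl), CC[Si](Cl)(CC)CC
Why: Routine silylation of the remaining secondary alcohol takes place under mildly basic conditions that do not open the terminal epoxide.

Step 8
Reactants: 10 (2R)-2-[(2S,4R)-2,4-bis(triethylsilyloxy)pentyl]oxirane; 11 11-bromoundec-1-ene
Product: 13 (2R,4S,6S)-2,4-bis(triethylsilyloxy)octadec-17-en-6-ol, via undec-10-enylmagnesium bromide 12 (not isolated)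
Conditions: 11, Mg, THF, rt to 40 °C; CuI (10 mol %), −40 °C; 10, −40 to −10 °C
Reagents that add atoms: none
Why: Copper-catalysed Grignard opening of a terminal epoxide is an SN2 attack at the unsubstituted C18, so C17–C18 is formed, C19 keeps its configuration and O19 appears as the only free hydroxyl of the chain.

Step 9
Reactants: 14 propargyl alcohol
Product: 15 (E)-3-(tributylstannyl)prop-2-en-1-ol
Conditions: Bu3SnH, AIBN (cat.), neat, 80 °C
Reagents that add atoms: tributyltin hydride, CCCC[SnH](CCCC)CCCC
Why: Radical hydrostannation of a terminal alkyne under equilibrating conditions favours the terminal E-vinylstannane, which is separable from the minor Z and internal isomers by chromatography.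

Step 10
Reactants: 15 (E)-3-(tributylstannyl)prop-2-en-1-ol
Product: 16 (E)-3-iodoprop-2-en-1-ol
Conditions: I2, CH2Cl2, 0 °C
Reagents that add atoms: iodine, II
Why: Iododestannylation is an ipso electrophilic substitution that proceeds with retention of the alkene geometry.

Step 11
Reactants: 13 (2R,4S,6S)-2,4-bis(triethylsilyloxy)octadec-17-en-6-ol; 16 (E)-3-iodoprop-2-en-1-ol
Product: 18 (2E,16S,18S,20R)-18,20-bis(triethylsilyloxy)henicos-2-ene-1,16-diol, via B-alkyl-9-BBN adduct 17 (not isolated)
Conditions: 9-BBN (2.2 equiv), THF, 0 °C to rt; then 16, PdCl2(dppf) (5 mol %), AsPh3, Cs2CO3, DMF/H2O, rt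
Reagents that add atoms: none
Why: Anti-Markovnikov hydroboration of the only alkene followed by B-alkyl Suzuki–Miyaura coupling forms C6–C7 with retention of the E geometry of the vinyl iodide, and the aqueous basic medium tolerates free hydroxyls and TES ethers.

Step 12
Reactants: 18 (2E,16S,18S,20R)-18,20-bis(triethylsilyloxy)henicos-2-ene-1,16-diol
Product: 19 (2S,3S,16S,18S,20R)-2,3-epoxy-18,20-bis(triethylsilyloxy)henicosane-1,16-diol
Conditions: Ti(OiPr)4 (0.2 equiv), L-(+)-DET (0.24 equiv), t-BuOOH, 4 Å molecular sieves, CH2Cl2, −20 °C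
Reagents that add atoms: tert-butyl hydroperoxide, CC(C)(C)OO
Why: Sharpless asymmetric epoxidation: the titanium–L-(+)-tartrate complex binds the allylic O4 and delivers oxygen to the alkene face that gives the (5S,6S)-trans-epoxide (the same sense as (E)-hex-2-en-1-ol to its (2S,3S)-epoxy alcohol), while the remote O19 hydroxyl has no alkene within reach.

Step 13
Reactants: 19 (2S,3S,16S,18S,20R)-2,3-epoxy-18,20-bis(triethylsilyloxy)henicosane-1,16-diol
Product: 20 (2R,3S,16S,18S,20R)-2,3-epoxy-16-hydroxy-18,20-bis(triethylsilyloxy)henicosanal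
Conditions: TEMPO (0.1 equiv), PhI(OAc)2 (1.1 equiv), CH2Cl2, 0 °C to rt
Reagents that add atoms: none
Why: Oxoammonium oxidation (TEMPO/PhI(OAc)2) discriminates sterically between the primary O4 and the secondary O19 hydroxyl, stops at the aldehyde in the absence of water and is free of base, so the epoxide and C5 are preserved.

Step 14
Reactants: 20 (2R,3S,16S,18S,20R)-2,3-epoxy-16-hydroxy-18,20-bis(triethylsilyloxy)henicosanal; 21 propiolic acid
Product: 22 O19 propiolate of epoxy aldehyde 20
Conditions: DCC, DMAP (0.1 equiv), CH2Cl2, −20 to 0 °C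
Reagents that add atoms: none
Why: Steglich esterification acylates the only remaining hydroxyl at oxygen, so C19 is retained, and low temperature with little DMAP limits conjugate addition to the propiolate.

Step 15
Reactants: 22 O19 propiolate of epoxy aldehyde 20
Product: 23 O19 3-iodopropiolate of epoxy aldehyde 20 (cyclisation precursor)
Conditions: NIS, AgNO3 (0.1 equiv), acetone, rt, dark
Reagents that add atoms: N-iodosuccinimide, O=C1CCC(=O)N1I
Why: Silver-catalysed electrophilic iodination of a terminal alkyne via the silver acetylide is a standard entry to 3-iodopropiolates and runs under neutral conditions that spare the aldehyde, the epoxide and the silyl ethers.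

Step 16
Reactants: 23 O19 3-iodopropiolate of epoxy aldehyde 20
Product: 25 (4R,5S,6S,19S)-5,6-epoxy-4-hydroxy-19-[(2S,4R)-2,4-bis(triethylsilyloxy)pentyl]nonadec-2-yn-19-olide (20-membered ynoate lactone), via alkynylchromium species 24 (not isolated)
Conditions: CrCl2 (10 equiv), N-[2-(4-isopropyl-4,5-dihydrooxazol-2-yl)-6-methylphenyl]methanesulfonamide (10 equiv, the enantiomer that delivers 25), Et3N (10 equiv), THF, rt; NiCl2 (0.5 equiv); 23 by syringe pump over 12 h (final about 2 mM), rt
Reagents that add atoms: none
Why: Divalent chromium, helped by zerovalent nickel that is formed from NiCl2, inserts into the weak C3–I bond and passes the alkynyl group on, reduces the iodopropiolate by two electrons to the trivalent alkynylchromium 24, which adds 1,2 to the C4 aldehyde and leaves a chromium alkoxide that is hydrolysed on work-up. The closest known reaction type is the Nozaki–Hiyama–Kishi alkynylation of aldehydes with 1-iodoalkynes, which has also served for medium and large ring closure; the ester on C1 only makes the C–I bond easier to reduce and the chromium acetylide less basic. The 20-membered ring closes by exo-trig attack of C3 on the C4 carbonyl carbon, the carbonyl oxygen ending outside the ring, and slow addition at high dilution favours this over dimerisation. C4 is controlled by the chiral oxazoline–sulfonamide on chromium, which must direct C3 to the Re face of the aldehyde to give 4R, syn to the C5–O bond; the trans-epoxy aldehyde by itself has only a weak Felkin/Cornforth preference for the 4,5-anti epimer, so reagent control has a realistic chance to dominate. The step needs aldehyde-only reactivity, which is secured because the substrate carries a single aldehyde, no acidic O–H, an ester, an epoxide and silyl ethers that organochromium reagents ignore, and a C5–H that is not removed in a neutral medium. The product keeps C1–C4 collinear, so O4 cannot reach C1.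

Step 17
Reactants: 25 (4R,5S,6S,19S)-5,6-epoxy-4-hydroxy-19-[(2S,4R)-2,4-bis(triethylsilyloxy)pentyl]nonadec-2-yn-19-olide
Product: 26 (4R,5S,6S,19S)-5,6-epoxy-4-hydroxy-19-[(2R,4R)-2,4-dihydroxypentyl]nonadec-2-yn-19-olide
Conditions: HF·pyridine, pyridine, THF, 0 °C
Reagents that add atoms: none
Why: Fluoride-induced cleavage of secondary TES ethers is fast in pyridine-buffered HF at 0 °C, mild enough for the epoxide, and it is done while C1–C4 is still a linear ynoate, so that no acid or fluoride ever meets the lactonisation-prone Z-γ-hydroxy enoate.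

Step 18
Reactants: 26 (4R,5S,6S,19S)-5,6-epoxy-4-hydroxy-19-[(2R,4R)-2,4-dihydroxypentyl]nonadec-2-yn-19-olide
Product: 27 (2Z,4R,5S,6S,19S)-5,6-epoxy-4-hydroxy-19-[(2R,4R)-2,4-dihydroxypentyl]nonadec-2-en-19-olide (CNP0461152.1)
Conditions: H2 (1 atm), Pd/CaCO3 poisoned with Pb(OAc)2, quinoline, EtOAc, rt
Reagents that add atoms: none
Why: Lindlar-type semihydrogenation adds hydrogen syn on the poisoned palladium surface and gives the Z C2=C3 enoate, quinoline and control of hydrogen uptake prevent over-reduction, and the neutral medium leaves the epoxide, the lactone and all six stereocentres untouched.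

Compound list
1 | methyl (R)-3-hydroxybutanoate | C[C@@H](O)CC(=O)OC | starting material
2 | methyl (R)-3-(triethylsilyloxy)butanoate | C[C@@H](O[Si](CC)(CC)CC)CC(=O)OC | intermediate
3 | (R)-3-(triethylsilyloxy)butanal | C[C@@H](O[Si](CC)(CC)CC)CC=O | intermediate
4 | O21 diisopinocampheylborinate of alcohol 5 | C[C@@H](O[Si](CC)(CC)CC)C[C@@H](OB([C@@H]1C[C@@H]2C[C@H]([C@H]1C)C2(C)C)[C@@H]1C[C@@H]2C[C@H]([C@H]1C)C2(C)C)CC=C | intermediate
5 | (4S,6R)-6-(triethylsilyloxy)hept-1-en-4-ol (C18–C24, 21,23-syn) | C[C@@H](O[Si](CC)(CC)CC)C[C@@H](O)CC=C | intermediate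
6 | tert-butyl (4S,6R)-6-(triethylsilyloxy)hept-1-en-4-yl carbonate | C[C@@H](O[Si](CC)(CC)CC)C[C@@H](OC(=O)OC(C)(C)C)CC=C | intermediate
7 | (4R,6S)-4-(iodomethyl)-6-[(2R)-2-(triethylsilyloxy)propyl]-1,3-dioxan-2-one (cis) | C[C@@H](O[Si](CC)(CC)CC)C[C@@H]1C[C@H](CI)OC(=O)O1 | intermediate
8 | (2R,4S,6R)-1-iodo-6-(triethylsilyloxy)heptane-2,4-diol | C[C@@H](O[Si](CC)(CC)CC)C[C@@H](O)C[C@@H](O)CI | intermediate
9 | (2S,4R)-1-[(2R)-oxiran-2-yl]-4-(triethylsilyloxy)pentan-2-ol | C[C@@H](O[Si](CC)(CC)CC)C[C@@H](O)C[C@@H]1CO1 | intermediate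
10 | (2R)-2-[(2S,4R)-2,4-bis(triethylsilyloxy)pentyl]oxirane (C18–C24, all-syn) | C[C@@H](O[Si](CC)(CC)CC)C[C@@H](O[Si](CC)(CC)CC)C[C@@H]1CO1 | intermediate
11 | 11-bromoundec-1-ene | C=CCCCCCCCCCBr | starting material
12 | undec-10-enylmagnesium bromide | C=CCCCCCCCCC[Mg]Br | intermediate
13 | (2R,4S,6S)-2,4-bis(triethylsilyloxy)octadec-17-en-6-ol (C7–C24, O19 free) | C[C@@H](O[Si](CC)(CC)CC)C[C@@H](O[Si](CC)(CC)CC)C[C@@H](O)CCCCCCCCCCC=C | intermediate
14 | propargyl alcohol | C#CCO | starting material
15 | (E)-3-(tributylstannyl)prop-2-en-1-ol | CCCC[Sn](CCCC)(CCCC)/C=C/CO | intermediate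
16 | (E)-3-iodoprop-2-en-1-ol | OC/C=C/I | intermediate
17 | B-alkyl-9-BBN adduct of 13 (boron on C7) | C[C@@H](O[Si](CC)(CC)CC)C[C@@H](O[Si](CC)(CC)CC)C[C@@H](O)CCCCCCCCCCCCB1C2CCCC1CCC2 | intermediate
18 | (2E,16S,18S,20R)-18,20-bis(triethylsilyloxy)henicos-2-ene-1,16-diol (C4–C24) | C[C@@H](O[Si](CC)(CC)CC)C[C@@H](O[Si](CC)(CC)CC)C[C@@H](O)CCCCCCCCCCCC/C=C/CO | intermediate
19 | (2S,3S,16S,18S,20R)-2,3-epoxy-18,20-bis(triethylsilyloxy)henicosane-1,16-diol | C[C@@H](O[Si](CC)(CC)CC)C[C@@H](O[Si](CC)(CC)CC)C[C@@H](O)CCCCCCCCCCCC[C@@H]1O[C@H]1CO | intermediate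
20 | (2R,3S,16S,18S,20R)-2,3-epoxy-16-hydroxy-18,20-bis(triethylsilyloxy)henicosanal | C[C@@H](O[Si](CC)(CC)CC)C[C@@H](O[Si](CC)(CC)CC)C[C@@H](O)CCCCCCCCCCCC[C@@H]1O[C@H]1C=O | intermediate
21 | propiolic acid | C#CC(=O)O | starting material
22 | O19 propiolate of epoxy aldehyde 20 | C[C@@H](O[Si](CC)(CC)CC)C[C@@H](O[Si](CC)(CC)CC)C[C@@H](OC(=O)C#C)CCCCCCCCCCCC[C@@H]1O[C@H]1C=O | intermediate
23 | O19 3-iodopropiolate of epoxy aldehyde 20 (cyclisation precursor) | C[C@@H](O[Si](CC)(CC)CC)C[C@@H](O[Si](CC)(CC)CC)C[C@@H](OC(=O)C#CI)CCCCCCCCCCCC[C@@H]1O[C@H]1C=O | intermediate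
24 | alkynylchromium species from 23 (trivalent chromium on C3, chloride and sulfonamidate ligand shown, the latter without its configuration, oxazoline N and solvent coordination not drawn) | C[C@@H](O[Si](CC)(CC)CC)C[C@@H](O[Si](CC)(CC)CC)C[C@@H](OC(=O)C#C[Cr](Cl)N(S(C)(=O)=O)c1c(C)cccc1C1=NC(C(C)C)CO1)CCCCCCCCCCCC[C@@H]1O[C@H]1C=O | intermediate
25 | (4R,5S,6S,19S)-5,6-epoxy-4-hydroxy-19-[(2S,4R)-2,4-bis(triethylsilyloxy)pentyl]nonadec-2-yn-19-olide | C[C@@H](O[Si](CC)(CC)CC)C[C@@H](O[Si](CC)(CC)CC)C[C@@H]1CCCCCCCCCCCC[C@@H]2O[C@H]2[C@H](O)C#CC(=O)O1 | intermediate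
26 | (4R,5S,6S,19S)-5,6-epoxy-4-hydroxy-19-[(2R,4R)-2,4-dihydroxypentyl]nonadec-2-yn-19-olide | C[C@@H](O)C[C@@H](O)C[C@@H]1CCCCCCCCCCCC[C@@H]2O[C@H]2[C@H](O)C#CC(=O)O1 | intermediate
27 | (2Z,4R,5S,6S,19S)-5,6-epoxy-4-hydroxy-19-[(2R,4R)-2,4-dihydroxypentyl]nonadec-2-en-19-olide (CNP0461152.1) | C[C@@H](O)C[C@@H](O)C[C@@H]1CCCCCCCCCCCC[C@@H]2O[C@H]2[C@H](O)/C=C\C(=O)O1 | target

Total step count: 18. Longest linear sequence: 16 steps (steps 1–8 and 11–18, from 1). Steps 9 and 10 form the side branch to 16.

Steps most likely to fail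

**Step 16.** What may go wrong is poor facial selectivity at C4. The ligand may fail to override the substrate bias toward the 4,5-anti alcohol, or the ligated chromium may cyclise so slowly that reductive loss of iodine competes.

The fallback moves stereocontrol from the C–C bond formation to a ketone reduction:
- Setting out from 23, the ring is closed with ligand-free CrCl2 and catalytic NiCl2 in THF/DMF at the same dilution. This should give 25 mixed with the C4 epimer F1.
- The unseparated alcohols are oxidised with Dess–Martin periodinane/NaHCO3 to the macrocyclic 4-oxo-2-ynoate F2.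
- This ynone is reduced with (S)-Alpine-Borane (from (−)-α-pinene and 9-BBN). This is a Midland reduction, a reaction known for 4-oxo-2-ynoates.
- In the reduction the alkyne plays the small group, so hydride is delivered to the face that gives 4R. The route is rejoined at 25.

**Step 18.** What may go wrong is translactonisation of O4 onto C1 while the polar free triol is hydrogenated and purified, together with over-reduction that is hard to separate at the last stage.

The fallback blocks O4 before the alkene is made:
- Setting out from 25, TESCl/imidazole should give the O4 TES ether F3.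
- Semihydrogenation over Pd/CaCO3 poisoned with Pb(OAc)2 with quinoline gives the tris-TES Z-enoate F4. This compound cannot lactonise and can be purified at leisure.
- A short treatment with pyridine-buffered HF·pyridine at 0 °C removes all three TES groups and rejoins the route at 27, bypassing 26.

**Step 14.** What may go wrong is consumption of propiolic acid and of the product by conjugate addition of DMAP and by N-acylurea formation, leaving the hindered O19 unacylated while the epoxy aldehyde degrades.

The fallback uses an acid with a blocked terminus: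
- Setting out from 20, 3-(trimethylsilyl)propiolic acid is coupled under Yamaguchi conditions (2,4,6-trichlorobenzoyl chloride, Et3N, DMAP, toluene) to the O19 3-(trimethylsilyl)propiolate F5.
- NIS with AgNO3 in DMF then exchanges silicon for iodine directly (ipso-iododesilylation of a silylalkyne). The route is rejoined at 23, bypassing 22.

Further compounds
F1 | step 16 | C4 epimer of 25 (4S, 4,5-anti) | C[C@@H](O[Si](CC)(CC)CC)C[C@@H](O[Si](CC)(CC)CC)C[C@@H]1CCCCCCCCCCCC[C@@H]2O[C@H]2[C@@H](O)C#CC(=O)O1
F2 | step 16 | macrocyclic 4-oxo-2-ynoate | C[C@@H](O[Si](CC)(CC)CC)C[C@@H](O[Si](CC)(CC)CC)C[C@@H]1CCCCCCCCCCCC[C@@H]2O[C@H]2C(=O)C#CC(=O)O1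
F3 | step 18 | O4 TES ether of 25 | C[C@@H](O[Si](CC)(CC)CC)C[C@@H](O[Si](CC)(CC)CC)C[C@@H]1CCCCCCCCCCCC[C@@H]2O[C@H]2[C@H](O[Si](CC)(CC)CC)C#CC(=O)O1
F4 | step 18 | tris-TES Z-enoate (O4, O21, O23 silylated target) | C[C@@H](O[Si](CC)(CC)CC)C[C@@H](O[Si](CC)(CC)CC)C[C@@H]1CCCCCCCCCCCC[C@@H]2O[C@H]2[C@H](O[Si](CC)(CC)CC)/C=C\C(=O)O1
F5 | step 14 | O19 3-(trimethylsilyl)propiolate of 20 | C[C@@H](O[Si](CC)(CC)CC)C[C@@H](O[Si](CC)(CC)CC)C[C@@H](OC(=O)C#C[Si](C)(C)C)CCCCCCCCCCCC[C@@H]1O[C@H]1C=O
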